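**Plan**

- Retrosynthesis: the anilide C–N bond is cut first, giving a C13 acid chloride that already carries the thioacetate and a 2-amino-3-(pyridyl)phenol. The C–S bond of the chain then goes back to a primary bromide and thioacetate.
- The pyridine is cut at C-2/C-3 and C-4/C-5. The enabling feature is that the 2-methylpyridin-4-yl ring has CH3 at C-2, the aryl group at C-4 and only H at C-3, C-5 and C-6. Its nitrogen, C-2 with the methyl group, C-6 and C-5 are therefore ring atoms 4, 3, 5 and 6 of a 3-methyl-1,2,4-triazine, and C-3/C-4 are the CH2 and the aryl-bearing carbon of the enamine of an aryl methyl ketone.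
- That ketone is an acetophenone with NO2 at C-2 and a benzyl ether at C-3, so the benzene ring has its adjacent C, N and O substituents in place before the pyridine exists. The triazine is cut into an amidrazone and glyoxal.
- Forward order: bought benzene ring (nitration, benzylation, enamine), triazine ring by cyclocondensation, pyridine ring by cycloaddition with loss of dinitrogen and pyrrolidine (no biaryl cross-coupling), one hydrogenation to free NH2 and OH, and the chain joined last by N-acylation.
- Stereochemistry: the target has no stereocentre and no stereogenic double bond, and the enamine alkene is terminal, so nothing has to be controlled. The stereocentres of the transient cycloadducts vanish on aromatisation.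

Key step: step 6

Remark on the chemistry: the ω-bromo C13 acid used for the side chain is taken as purchasable from a specialty supplier; every isolated compound of the route is achiral.

**Route**

Step 1
Reactants: 1 3-hydroxyacetophenone
Product: 2 1-(3-hydroxy-2-nitrophenyl)ethanone
Conditions: HNO3 (70%, 1.1 equiv), AcOH, 10–15 °C; chromatography on silica to remove the 4- and 6-nitro isomers
Reagents that add atoms: nitric acid, O[N+](=O)[O-]
Why: Electrophilic aromatic nitration in which the hydroxyl group directs ortho and para, so that attack at the ortho position between OH and acetyl should give 2 as one separable component of the regioisomer mixture usual for 3-acylphenols.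

Step 2
Reactants: 2 1-(3-hydroxy-2-nitrophenyl)ethanone
Product: 3 1-[3-(benzyloxy)-2-nitrophenyl]ethanone
Conditions: BnBr (1.1 equiv), K2CO3 (1.5 equiv), DMF, rt → 50 °C
Reagents that add atoms: benzyl bromide, BrCc1ccccc1
Why: Williamson ether synthesis, in which carbonate deprotonates the acidic ortho-nitrophenol and the phenoxide displaces bromide from benzyl bromide while the methyl ketone is left alone by this weak base.

Step 3
Reactants: 3 1-[3-(benzyloxy)-2-nitrophenyl]ethanone
Product: 4 1-{1-[3-(benzyloxy)-2-nitrophenyl]ethenyl}pyrrolidine (crude, used at once)
Conditions: pyrrolidine (6 equiv), TiCl4 (0.6 equiv), toluene, 0 °C → rt, Ar; filtration under Ar, evaporation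
Reagents that add atoms: pyrrolidine, C1CCNC1
Why: Titanium tetrachloride-mediated enamine condensation, the standard access to enamines of aryl methyl ketones, in which TiCl4 activates the carbonyl group and binds the water as TiO2 while excess pyrrolidine takes up the HCl, and a methyl ketone can give only the terminal enamine.

Step 4
Reactants: 5 ethyl acetimidate hydrochloride
Product: 6 acetamidrazone hydrochloride
Conditions: anhydrous hydrazine (1.0 equiv), EtOH, −10 → 0 °C; precipitation with Et2O
Reagents that add atoms: hydrazine, NN
Why: Addition–elimination of hydrazine at the activated carbon of the Pinner imidate salt displaces ethanol, and one equivalent at low temperature should stop the reaction at the mono-adduct, which is kept as its hydrochloride.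

Step 5
Reactants: 6 acetamidrazone hydrochloride; 7 glyoxal (40% aqueous solution)
Product: 9 3-methyl-1,2,4-triazine, via glyoxal monohydrazone 8 (not isolated)
Conditions: NaHCO3 (1.0 equiv), H2O–MeOH, 0 °C → rt; CH2Cl2 extraction, bulb-to-bulb distillation
Reagents that add atoms: none
Why: Cyclocondensation of an amidrazone with a 1,2-dicarbonyl compound, the classical 1,2,4-triazine synthesis, in which the hydrazine-type NH2 forms hydrazone 8 and the amidine NH2 then condenses with the second aldehyde, aromatisation driving the loss of the second water.

Step 6
Reactants: 4 1-{1-[3-(benzyloxy)-2-nitrophenyl]ethenyl}pyrrolidine; 9 3-methyl-1,2,4-triazine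
Product: 12 4-[3-(benzyloxy)-2-nitrophenyl]-2-methylpyridine, via bicyclic cycloadduct 10 (not isolated), via dihydropyridine 11 (not isolated)
Conditions: 9 (1.5 equiv), 1,4-dioxane, 4 Å molecular sieves, Ar, 60 → 100 °C, sealed tube
Reagents that add atoms: none
Why: This is an inverse-electron-demand Diels–Alder reaction of the Boger pyridine synthesis type: the electron-rich alkene of enamine 4 adds as the 2π partner across C-3 and C-6 of the electron-poor azadiene 9, its CH2 bonding to C-3 and its amine-bearing carbon to C-6, which closes the new six-membered ring by [4+2] cycloaddition in bicycle 10. Retro-[4+2] loss of ring nitrogens 1 and 2 as dinitrogen gives the 3,4-dihydropyridine 11, and 1,2-elimination of pyrrolidine across C-3/C-4 aromatises it, so the pyridine C-2/C-3 and C-4/C-5 bonds are the two new bonds and no oxidant is needed. The closest known reactions are those of 1,2,4-triazines with pyrrolidine enamines of aryl methyl ketones, which give 4-arylpyridines; the 3-methyl group makes 9 a less electron-poor diene, which is why heating in dioxane is planned. No stereocentre is created in 12, since the three stereocentres of 10 and the one of 11 disappear on aromatisation. The selectivity required is regioselectivity, and it is secured by polarisation: C-3 of the triazine, between two ring nitrogens, is the most electrophilic carbon and the unsubstituted CH2 of 4 is the nucleophilic and least hindered terminus, so methyl is placed at C-2 and the aryl group at C-4. The nitro group and the benzyl ether offer no acidic hydrogen that could protonate the enamine, and the ortho-nitro group turns the arene out of the enamine plane so that it does not drain electron density from the alkene.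

Step 7
Reactants: 12 4-[3-(benzyloxy)-2-nitrophenyl]-2-methylpyridine
Product: 14 2-amino-3-(2-methylpyridin-4-yl)phenol, via benzyloxyaniline 13 (not isolated)
Conditions: H2 (1 atm), Pd/C (10 wt % Pd), EtOH–AcOH (10:1), rt; filtration under Ar, NaHCO3 work-up; used without storage
Reagents that add atoms: none
Why: Heterogeneous catalytic hydrogenation reduces the aromatic nitro group to the amine (13) and then hydrogenolyses the benzylic C–O bond of the aryl benzyl ether in the same operation, acetic acid protonating the pyridine nitrogen so that it should not poison the palladium surface, while a pyridine ring is not reduced over Pd/C at 1 atm.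

Step 8
Reactants: 15 13-bromotridecanoic acid
Product: 16 13-(acetylsulfanyl)tridecanoic acid
Conditions: KSAc (2.2 equiv), DMF, rt; then 1 M HCl
Reagents that add atoms: potassium thioacetate, CC(=O)[S-].[K+]
Why: Bimolecular nucleophilic substitution of a primary bromide by the soft thioacetate anion in a dipolar aprotic solvent, the acid being present as its far less nucleophilic potassium carboxylate until the acidic work-up.

Step 9
Reactants: 16 13-(acetylsulfanyl)tridecanoic acid
Product: 17 13-(acetylsulfanyl)tridecanoyl chloride (crude, used at once)
Conditions: (COCl)2 (1.5 equiv), DMF (cat.), CH2Cl2, 0 °C → rt; evaporation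
Reagents that add atoms: oxalyl chloride, O=C(Cl)C(=O)Cl
Why: Vilsmeier-type activation, in which catalytic DMF and oxalyl chloride form the chloroiminium salt that converts the carboxylic acid into its chloride with release of CO, CO2 and HCl, conditions a thioester tolerates.

Step 10
Reactants: 14 2-amino-3-(2-methylpyridin-4-yl)phenol; 17 13-(acetylsulfanyl)tridecanoyl chloride
Product: 18 echinoclathrine B (S-(13-{[2-hydroxy-6-(2-methylpyridin-4-yl)phenyl]amino}-13-oxotridecyl) ethanethioate)
Conditions: 17 (1.0 equiv, added dropwise in EtOAc), EtOAc–sat. aq. NaHCO3, 0 °C → rt, Ar
Reagents that add atoms: none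
Why: Schotten–Baumann acylation, in which the aniline nitrogen is the most nucleophilic site of the 2-aminophenol at bicarbonate pH, one equivalent of 17 limits double acylation, and the thioacetate is far less electrophilic than the acid chloride and should keep its acetyl group at 0 °C.

**Compound list**

1 | 3-hydroxyacetophenone, 1-(3-hydroxyphenyl)ethanone | CC(=O)c1cccc(O)c1 | starting material
2 | 1-(3-hydroxy-2-nitrophenyl)ethanone | CC(=O)c1cccc(O)c1[N+](=O)[O-] | intermediate
3 | 1-[3-(benzyloxy)-2-nitrophenyl]ethanone | CC(=O)c1cccc(OCc2ccccc2)c1[N+](=O)[O-] | intermediate
4 | 1-{1-[3-(benzyloxy)-2-nitrophenyl]ethenyl}pyrrolidine | C=C(N1CCCC1)c1cccc(OCc2ccccc2)c1[N+](=O)[O-] | intermediate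
5 | ethyl acetimidate hydrochloride (ethyl ethanimidate hydrochloride) | CCOC(C)=N.Cl | starting material
6 | acetamidrazone hydrochloride (ethanimidohydrazide hydrochloride) | CC(N)=NN.Cl | intermediate
7 | glyoxal (ethanedial), 40% aqueous solution | O=CC=O | starting material
8 | glyoxal mono(acetamidrazone), CH3C(NH2)=N–N=CH–CHO, transient in step 5 | CC(N)=NN=CC=O | intermediate
9 | 3-methyl-1,2,4-triazine | Cc1nccnn1 | intermediate
10 | 7-[3-(benzyloxy)-2-nitrophenyl]-4-methyl-7-(pyrrolidin-1-yl)-2,3,5-triazabicyclo[2.2.2]octa-2,5-diene, racemic, transient in step 6 | C1=NC2(C)N=NC1C(N3CCCC3)(c3cccc(OCc4ccccc4)c3[N+](=O)[O-])C2 | intermediate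
11 | 4-[3-(benzyloxy)-2-nitrophenyl]-2-methyl-4-(pyrrolidin-1-yl)-3,4-dihydropyridine, racemic, transient in step 6 | CC1=NC=CC(N2CCCC2)(c2cccc(OCc3ccccc3)c2[N+](=O)[O-])C1 | intermediate
12 | 4-[3-(benzyloxy)-2-nitrophenyl]-2-methylpyridine | Cc1cc(-c2cccc(OCc3ccccc3)c2[N+](=O)[O-])ccn1 | intermediate
13 | 2-(benzyloxy)-6-(2-methylpyridin-4-yl)aniline, transient in step 7 | Cc1cc(-c2cccc(OCc3ccccc3)c2N)ccn1 | intermediate
14 | 2-amino-3-(2-methylpyridin-4-yl)phenol | Cc1cc(-c2cccc(O)c2N)ccn1 | intermediate
15 | 13-bromotridecanoic acid | BrCCCCCCCCCCCCC(=O)O | starting material
16 | 13-(acetylsulfanyl)tridecanoic acid | CC(=O)SCCCCCCCCCCCCC(=O)O | intermediate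
17 | 13-(acetylsulfanyl)tridecanoyl chloride | CC(=O)SCCCCCCCCCCCCC(=O)Cl | intermediate
18 | echinoclathrine B | CC(=O)SCCCCCCCCCCCCC(=O)Nc1c(O)cccc1-c1ccnc(C)c1 | target

**Count and risks**

Total step count: 10. Longest linear sequence: 6 steps (steps 1, 2, 3, 6, 7 and 10). The triazine branch (steps 4 and 5) and the chain branch (steps 8 and 9) each join it after two steps.

Steps most likely to fail:

1. Step 6. The cycloaddition may be too slow, because the methyl group makes the triazine a weaker diene and the enamine is hindered by its ortho substituent, so thermal decay of the enamine could outrun pyridine formation. The fallback keeps the triazine-to-pyridine logic but uses an activated diene. It sets out from 4 and 7 and returns at 14. Glyoxal 7 and bought ethyl oxalamidrazonate (CCOC(=O)C(N)=NN) are condensed in EtOH at rt to ethyl 1,2,4-triazine-3-carboxylate F1. Its ester group lowers the diene LUMO so that cycloaddition with 4 should proceed in CHCl3 at 25–45 °C, with the same regiochemistry and the same loss of dinitrogen and pyrrolidine, to give ethyl 4-[3-(benzyloxy)-2-nitrophenyl]pyridine-2-carboxylate F2. NaBH4 with CaCl2 in EtOH–THF at 0 °C reduces the picolinate ester, leaving the nitro group, to {4-[3-(benzyloxy)-2-nitrophenyl]pyridin-2-yl}methanol F3. SOCl2 in CH2Cl2 converts it into 4-[3-(benzyloxy)-2-nitrophenyl]-2-(chloromethyl)pyridine F4, handled as its hydrochloride. Hydrogenation (H2, Pd/C, EtOH, rt) then hydrogenolyses the picolyl C–Cl bond to the methyl group while reducing the nitro group and cleaving the benzyl ether, which gives 14.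

2. Step 3. Condensation at the hindered ketone may stay incomplete, and the enamine may be lost by hydrolysis during filtration and evaporation, by displacement of the activated nitro group by pyrrolidine, or by oxygen transfer from the neighbouring nitro group. The fallback sets out from 3 (with 9) and returns at 12. The enamine is no longer prepared and isolated. It is generated catalytically in the cycloaddition flask from 3, 9, pyrrolidine (0.2–1.0 equiv) and 4 Å molecular sieves in CHCl3 or dioxane at 45–80 °C. It is trapped by the triazine as it forms and the pyrrolidine released on aromatisation re-enters the cycle, so neither TiCl4 nor a stock of free enamine is needed and no new compound arises (F0).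

3. Step 10. Acylation may go to the phenol oxygen or to both heteroatoms, the doubly ortho-substituted aniline nitrogen may react slowly, and acetyl transfer from sulfur to nitrogen or thioester hydrolysis may occur in the basic medium. The fallback brings the sulfur in last. It sets out from 15 and 14 and returns at 18. Acid 15 is converted with (COCl)2 and catalytic DMF into 13-bromotridecanoyl chloride F5. This acylates 14 under the conditions of step 10, and since no thioester is present an excess can be used and any aryl ester cleaved afterwards by brief K2CO3/MeOH at 0 °C, giving 13-bromo-N-[2-hydroxy-6-(2-methylpyridin-4-yl)phenyl]tridecanamide F6. Displacement of the bromide with KSAc in DMF at rt, where the phenol stays protonated, then gives 18.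

**Further compounds**

F1 | step 6 | ethyl 1,2,4-triazine-3-carboxylate | CCOC(=O)c1nccnn1
F2 | step 6 | ethyl 4-[3-(benzyloxy)-2-nitrophenyl]pyridine-2-carboxylate | CCOC(=O)c1cc(-c2cccc(OCc3ccccc3)c2[N+](=O)[O-])ccn1
F3 | step 6 | {4-[3-(benzyloxy)-2-nitrophenyl]pyridin-2-yl}methanol | OCc1cc(-c2cccc(OCc3ccccc3)c2[N+](=O)[O-])ccn1
F4 | step 6 | 4-[3-(benzyloxy)-2-nitrophenyl]-2-(chloromethyl)pyridine | ClCc1cc(-c2cccc(OCc3ccccc3)c2[N+](=O)[O-])ccn1
F0 | step 3 | none | none
F5 | step 10 | 13-bromotridecanoyl chloride | O=C(Cl)CCCCCCCCCCCCBr
F6 | step 10 | 13-bromo-N-[2-hydroxy-6-(2-methylpyridin-4-yl)phenyl]tridecanamide | Cc1cc(-c2cccc(O)c2NC(=O)CCCCCCCCCCCCBr)ccn1
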